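The route rests on disconnecting ring A at C1–C10 and C4=C5: a Robinson-type annulation of a C5 ketone with tert-butyl 3-oxopent-4-enoate. It exploits quaternary C10 lying between C5 and C4, the latter bearing ester-level C19, in ring A (C1–C5, C10). In one operation the step forms both bonds, closes ring A and sets C10 under control of C9. Its precursor is the complete, enantiopure bicyclo[3.2.1]octane (C8, C9, C11–C16) carrying on C9 an α-methyl α′-(dimethoxymethyl) ketone chain (C10, C20, C5, C6), with C7 as a silyl ether and the C16/C17 diol as an acetonide. The bicycle comes from an asymmetric Diels–Alder reaction, a gold-catalysed cyclisation and an exo Mukaiyama–Michael addition.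

Key step: step 18

Assumption: the (R)-oxazaborolidinium catalyst of step 3 is taken to expose the enal face that leads to the (R)-configured adduct; if the sense proves opposite, the (S)-catalyst is used and nothing else changes.
Assumption: the target is handled as the open aldehydo acid that is drawn; ring–chain tautomerism between the C19 acid and the C6 aldehyde does not change the synthetic problem.

Atom labels (C1–C20) are kaurane labels of the target.

Step 1
Reactants: 1 pent-4-ynal; 2 formaldehyde (37 % in water)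
Product: 3 2-methylidenepent-4-ynal
Conditions: pyrrolidine (10 mol %), EtCO2H (10 mol %), i-PrOH, 45 °C
Reagents that add atoms: none
Why: Amine-catalysed Mannich condensation–elimination (α-methylenation of an aldehyde) should turn the CH2 next to CHO into the 1,1-disubstituted enal without touching the terminal alkyne.

Step 2
Reactants: 4 methyl vinyl ketone
Product: 5 2-[(triisopropylsilyl)oxy]buta-1,3-diene
Conditions: i-Pr3SiOTf, Et3N, Et2O, 0 °C → rt
Reagents that add atoms: triisopropylsilyl trifluoromethanesulfonate (CC(C)[Si](OS(=O)(=O)C(F)(F)F)(C(C)C)C(C)C)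
Why: Soft enolisation and O-silylation of the methyl ketone gives the 2-silyloxy diene, and the bulky silyl group makes it robust enough for an acid-catalysed cycloaddition.

Step 3
Reactants: 3 2-methylidenepent-4-ynal; 5 2-[(triisopropylsilyl)oxy]buta-1,3-diene
Product: 6 (R)-1-(prop-2-yn-1-yl)-4-[(triisopropylsilyl)oxy]cyclohex-3-ene-1-carbaldehyde
Conditions: (R)-o-tolyl oxazaborolidine derived from (R)-α,α-diphenylprolinol (20 mol %), HNTf2 (18 mol %), CH2Cl2, −78 → −40 °C
Reagents that add atoms: none
Why: Catalytic enantioselective Diels–Alder reaction of an α-substituted acrolein, in which the diene terminus next to the silyloxy carbon bonds to the enal β-carbon ("para" adduct, enol ether C12=C13 on the C14 side) and the catalyst-bound enal is attacked on one face, which sets quaternary C8, the stereocentre from which all others follow.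

Step 4
Reactants: 6 (R)-1-(prop-2-yn-1-yl)-4-[(triisopropylsilyl)oxy]cyclohex-3-ene-1-carbaldehyde
Product: 7 (R)-{1-(prop-2-yn-1-yl)-4-[(triisopropylsilyl)oxy]cyclohex-3-en-1-yl}methanol
Conditions: NaBH4, EtOH, 0 °C
Reagents that add atoms: none
Why: Borohydride reduction of the neopentyl aldehyde (C7) should leave the silyl enol ether and the alkyne untouched.

Step 5
Reactants: 7 (R)-{1-(prop-2-yn-1-yl)-4-[(triisopropylsilyl)oxy]cyclohex-3-en-1-yl}methanol
Product: 8 tert-butyldimethylsilyl ether of 7
Conditions: t-BuMe2SiCl, imidazole, DMF, rt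
Reagents that add atoms: tert-butyldimethylsilyl chloride (CC(C)(C)[Si](C)(C)Cl)
Why: Standard silylation of the primary alcohol, needed so that the hydroxyl cannot add to the gold-activated alkyne in the next step.

Step 6
Reactants: 8 tert-butyldimethylsilyl ether of 7
Product: 9 5-{[(tert-butyldimethylsilyl)oxy]methyl}-7-methylidenebicyclo[3.2.1]octan-2-one (C12 ketone; CH2OSi on bridgehead C8; C16=C17)
Conditions: Ph3PAuCl (5 mol %), AgBF4 (5 mol %), CH2Cl2/MeOH 10:1, rt
Reagents that add atoms: none
Why: Gold-catalysed 5-exo-dig carbocyclisation of a silyl enol ether onto a terminal alkyne (Conia-ene type), in which C13 attacks the internal alkyne carbon C16 and methanol protonates the vinyl–gold bond and takes the silyl group; bridgehead C13 is fixed by the tether from C8.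

Step 7
Reactants: 9 bicyclic ketone
Product: 10 diol of 9 with exo OH and endo CH2OH on C16
Conditions: OsO4 (2 mol %), N-methylmorpholine N-oxide, acetone/H2O, rt
Reagents that add atoms: N-methylmorpholine N-oxide (C[N+]1([O-])CCOCC1); water (O)
Why: Catalytic dihydroxylation (Upjohn conditions) should occur on the exo face of C16=C17 because the endo face is screened by the C11–C12 part of the three-carbon bridge, which places the C16 hydroxyl exo as in the target.

Step 8
Reactants: 10 diol
Product: 11 acetonide of 10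
Conditions: 2-methoxypropene, pyridinium p-toluenesulfonate (cat.), CH2Cl2, 0 °C
Reagents that add atoms: 2-methoxypropene (C=C(C)OC)
Why: Acid-catalysed ketalisation of the 1,2-diol under mild, methanol-poor conditions that leave the ketone and the silyl ether alone.

Step 9
Reactants: 11 acetonide ketone
Product: 13 bicyclo[3.2.1]oct-3-en-2-one (C9=C11, C12 ketone) bearing CH2OSi on C8 and the C16/C17 acetonide, via trimethylsilyl enol ether 12 (not isolated)
Conditions: LiN(i-Pr)2, Me3SiCl, THF, −78 °C; then Pd(OAc)2, MeCN, rt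
Reagents that add atoms: none
Why: Saegusa–Ito oxidation; the ketone can enolise only towards C11 because C13 is a bridgehead, so the C9=C11 double bond is formed regiospecifically.

Step 10
Reactants: 14 methyl propanoate
Product: 15 1-methoxy-1-[(trimethylsilyl)oxy]prop-1-ene (E/Z mixture)
Conditions: LiN(i-Pr)2, Me3SiCl, THF, −78 °C
Reagents that add atoms: chlorotrimethylsilane (C[Si](C)(C)Cl)
Why: Kinetic ester enolisation and O-silylation gives the silyl ketene acetal, a strong and non-ionisable carbon nucleophile.

Step 11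
Reactants: 13 bicyclic enone; 15 silyl ketene acetal
Product: 17 methyl 2-(bicyclyl)propanoate with C12 ketone (C9 exo-substituted; both C10 epimers), via trichlorotitanium enolate 16 (not isolated)
Conditions: TiCl4, CH2Cl2, −78 °C; then aq. NaHCO3
Reagents that add atoms: none
Why: Mukaiyama–Michael addition to the TiCl4-activated enone should take place at C9 from the exo face (anti to the C15–C16 bridge, while the acetonide covers the endo face), which places C10 axial on ring C as in the target; the C10 configuration is of no consequence.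

Step 12
Reactants: 17 keto ester
Product: 18 C11=C12 enol triflate of 17
Conditions: KN(SiMe3)2, PhNTf2, THF, −78 → 0 °C
Reagents that add atoms: N-phenylbis(trifluoromethanesulfonimide) (O=S(=O)(N(c1ccccc1)S(=O)(=O)C(F)(F)F)C(F)(F)F)
Why: Kinetic deprotonation of the ketone at C11 (its only enolisable position, and more acidic than the ester α-CH) followed by O-sulfonylation gives the enol triflate.

Step 13
Reactants: 18 enol triflate
Product: 19 methyl 2-(bicyclyl)propanoate with C11 and C12 as CH2 (both C10 epimers)
Conditions: H2 (1 atm), PtO2, K2CO3, EtOAc, rt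
Reagents that add atoms: none
Why: Catalytic hydrogenolysis of an enol triflate replaces the former C12 carbonyl by CH2, with carbonate buffering the triflic acid so that acetonide and silyl ether survive.

Step 14
Reactants: 19 ester; 20 1,3-dithiane
Product: 22 2-acyl-1,3-dithiane (C5 ketone; C6 as dithiane carbon), via 2-lithio-1,3-dithiane 21 (not isolated)
Conditions: n-BuLi, THF, −30 °C; then 19, −78 → 0 °C (2.4 equiv of 21)
Reagents that add atoms: none
Why: Acylation of a lithiated dithiane by an ester (Corey–Seebach chemistry), in which the acidic 2-acyl dithiane product is deprotonated by the second equivalent and thus protected from a second addition.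

Step 15
Reactants: 22 2-acyl-1,3-dithiane
Product: 23 1,1-dimethoxy-3-(bicyclyl)butan-2-one (C5 ketone, C6 dimethyl acetal; both C10 epimers)
Conditions: PhI(OCOCF3)2, NaHCO3, MeOH, 0 °C
Reagents that add atoms: methanol (CO)
Why: Oxidative dithiane cleavage by a hypervalent iodine reagent in methanol, where the thionium ion is trapped twice by methanol and the dimethyl acetal is formed directly under buffered conditions.

Step 16
Reactants: 24 tert-butyl acetate; 25 acrolein
Product: 26 tert-butyl 3-hydroxypent-4-enoate (racemic)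
Conditions: LiN(i-Pr)2, THF, −78 °C
Reagents that add atoms: none
Why: Aldol addition of the lithium ester enolate to acrolein, which at low temperature is a clean 1,2-addition.

Step 17
Reactants: 26 tert-butyl 3-hydroxypent-4-enoate
Product: 27 tert-butyl 3-oxopent-4-enoate
Conditions: Dess–Martin periodinane, NaHCO3, CH2Cl2, 0 °C; used at once
Reagents that add atoms: none
Why: Mild oxidation of the allylic alcohol to the vinyl ketone keto ester, which is used immediately because it polymerises on standing.

Step 18
Reactants: 23 ketone acetal; 27 tert-butyl 3-oxopent-4-enoate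
Product: 30 ring A enone (C3 ketone, C4 tert-butyl ester, C4=C5, C5 dimethoxymethyl, quaternary C10), via Michael adduct 28 (not isolated), via aldol adduct 29 (not isolated)
Conditions: Cs2CO3, MeCN, rt → 50 °C; 27 (3 equiv) added by syringe pump over 12 h
Reagents that add atoms: none
Why: Cs2CO3 reversibly forms the tetrasubstituted C10 enolate of 23 (the acetal C–H on C6 is not removed), which adds to the vinyl terminus C1 of 27, after which the β-keto ester methylene C4 attacks the activated C5 ketone and water is lost by E1cB; this is a Robinson annulation with a 3-oxopent-4-enoate. Ring A is closed by a 6-(enolendo)-exo-trig aldol addition followed by dehydration to the conjugated alkylidene β-keto ester. The new stereocentre C10 is controlled by C9, since allylic 1,3-strain holds H9 in the enolate plane facing C5, so that quaternary C8 covers one face and C11 the other, and the acceptor adds anti to C8. Both C10 epimers of 23 give the same enolate and therefore converge. The step needs enolisation towards C10 at a rate that competes with self-condensation of 27, which is served by the slow addition of excess 27 and the non-acidic acetal C–H, and it needs the size difference between C8 and C11 for facial control.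

Step 19
Reactants: 30 ring A enone
Product: 32 β-keto ester with C4 (methyl C18 equatorial, tert-butyl ester axial) and C5 (H anti to C20) set, via lithium enolate 31 (not isolated)
Conditions: Li, NH3/THF, t-BuOH (1 equiv), −78 °C; isoprene; then MeI, −78 → −33 °C
Reagents that add atoms: iodomethane (CI)
Why: Reductive alkylation of an enone by dissolving metal; with the bulky bicycle equatorial and C20 axial on ring A, C5 is protonated axially anti to C20 and the remaining β-keto ester enolate is methylated at C4 on the face away from C20.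

Step 20
Reactants: 32 β-keto ester
Product: 33 C2=C3 enol triflate of 32
Conditions: KN(SiMe3)2, PhNTf2, THF, −78 → 0 °C
Reagents that add atoms: N-phenylbis(trifluoromethanesulfonimide) (O=S(=O)(N(c1ccccc1)S(=O)(=O)C(F)(F)F)C(F)(F)F)
Why: The C3 ketone can enolise only towards C2 because C4 is quaternary, and O-sulfonylation of that enolate gives the enol triflate.

Step 21
Reactants: 33 enol triflate
Product: 34 ring A with C2 and C3 as CH2 (tert-butyl ester, dimethyl acetal, acetonide and silyl ether intact)
Conditions: H2 (1 atm), PtO2, K2CO3, EtOAc, rt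
Reagents that add atoms: none
Why: Catalytic hydrogenolysis of the enol triflate, as in step 13, removes the C3 oxygen under buffered, neutral conditions.

Step 22
Reactants: 34 silyl ether
Product: 35 C7 primary alcohol
Conditions: Bu4NF, THF, rt
Reagents that add atoms: none
Why: Fluoride-induced desilylation of the primary silyl ether, to which acetals and the tert-butyl ester are inert.

Step 23
Reactants: 35 C7 alcohol
Product: 36 C7 aldehyde (C6 dimethyl acetal, acetonide, tert-butyl ester)
Conditions: Dess–Martin periodinane, NaHCO3, CH2Cl2, rt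
Reagents that add atoms: none
Why: Oxidation of the neopentyl primary alcohol to the aldehyde on quaternary C8, which cannot enolise.

Step 24
Reactants: 36 protected aldehyde
Product: 37 target CNP0159160.1
Conditions: CF3CO2H/CH2Cl2/H2O 5:5:1, 0 °C → rt
Reagents that add atoms: water (O)
Why: Acid hydrolysis should cleave the dimethyl acetal, the acetonide and the tert-butyl ester (alkyl–oxygen cleavage) in one operation, under conditions mild enough to leave C5 next to the new aldehyde unchanged.

Compound list
1 | pent-4-ynal | C#CCCC=O | starting material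
2 | formaldehyde | C=O | starting material
3 | 2-methylidenepent-4-ynal | C=C(CC#C)C=O | intermediate
4 | methyl vinyl ketone | CC(=O)C=C | starting material
5 | 2-[(triisopropylsilyl)oxy]buta-1,3-diene | C=CC(=C)O[Si](C(C)C)(C(C)C)C(C)C | intermediate
6 | (R)-1-(prop-2-yn-1-yl)-4-[(triisopropylsilyl)oxy]cyclohex-3-ene-1-carbaldehyde | O=C[C@]1(CC#C)CCC(O[Si](C(C)C)(C(C)C)C(C)C)=CC1 | intermediate
7 | (R)-{1-(prop-2-yn-1-yl)-4-[(triisopropylsilyl)oxy]cyclohex-3-en-1-yl}methanol | OC[C@]1(CC#C)CCC(O[Si](C(C)C)(C(C)C)C(C)C)=CC1 | intermediate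
8 | tert-butyldimethylsilyl ether of 7 | CC(C)(C)[Si](C)(C)OC[C@]1(CC#C)CCC(O[Si](C(C)C)(C(C)C)C(C)C)=CC1 | intermediate
9 | 5-{[(tert-butyldimethylsilyl)oxy]methyl}-7-methylidenebicyclo[3.2.1]octan-2-one | C1CC(=O)[C@@H]2C[C@@]1(CO[Si](C)(C)C(C)(C)C)CC2=C | intermediate
10 | diol of 9 (C16 exo OH, C17 CH2OH) | C1CC(=O)[C@@H]2C[C@@]1(CO[Si](C)(C)C(C)(C)C)C[C@]2(O)CO | intermediate
11 | acetonide of 10 | C1CC(=O)[C@@H]2C[C@@]1(CO[Si](C)(C)C(C)(C)C)C[C@]2(OC(C)(C)O3)C3 | intermediate
12 | trimethylsilyl enol ether of 11 (C11=C12) | C1C=C(O[Si](C)(C)C)[C@@H]2C[C@@]1(CO[Si](C)(C)C(C)(C)C)C[C@]2(OC(C)(C)O3)C3 | intermediate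
13 | bicyclic enone (C9=C11, C12 ketone) | C1=CC(=O)[C@@H]2C[C@@]1(CO[Si](C)(C)C(C)(C)C)C[C@]2(OC(C)(C)O3)C3 | intermediate
14 | methyl propanoate | CCC(=O)OC | starting material
15 | 1-methoxy-1-[(trimethylsilyl)oxy]prop-1-ene | CC=C(OC)O[Si](C)(C)C | intermediate
16 | trichlorotitanium enolate of 17 | COC(=O)C(C)[C@@H]1C=C(O[Ti](Cl)(Cl)Cl)[C@@H]2C[C@@]1(CO[Si](C)(C)C(C)(C)C)C[C@]2(OC(C)(C)O3)C3 | intermediate
17 | methyl 2-(bicyclyl)propanoate with C12 ketone (C10 epimers) | COC(=O)C(C)[C@@H]1CC(=O)[C@@H]2C[C@@]1(CO[Si](C)(C)C(C)(C)C)C[C@]2(OC(C)(C)O3)C3 | intermediate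
18 | C11=C12 enol triflate of 17 | COC(=O)C(C)[C@@H]1C=C(OS(=O)(=O)C(F)(F)F)[C@@H]2C[C@@]1(CO[Si](C)(C)C(C)(C)C)C[C@]2(OC(C)(C)O3)C3 | intermediate
19 | methyl 2-(bicyclyl)propanoate, C12 deoxygenated (C10 epimers) | COC(=O)C(C)[C@@H]1CC[C@@H]2C[C@@]1(CO[Si](C)(C)C(C)(C)C)C[C@]2(OC(C)(C)O3)C3 | intermediate
20 | 1,3-dithiane | C1CSCSC1 | starting material
21 | 2-lithio-1,3-dithiane | [Li]C1SCCCS1 | intermediate
22 | 2-acyl-1,3-dithiane (C5 ketone, C6 dithiane) | O=C(C1SCCCS1)C(C)[C@@H]2CC[C@@H]3C[C@@]2(CO[Si](C)(C)C(C)(C)C)C[C@]3(OC(C)(C)O4)C4 | intermediate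
23 | 1,1-dimethoxy-3-(bicyclyl)butan-2-one, the annulation precursor (C10 epimers) | CC(C(=O)C(OC)OC)[C@@H]1CC[C@@H]2C[C@@]1(CO[Si](C)(C)C(C)(C)C)C[C@]2(OC(C)(C)O3)C3 | intermediate
24 | tert-butyl acetate | CC(=O)OC(C)(C)C | starting material
25 | acrolein | C=CC=O | starting material
26 | tert-butyl 3-hydroxypent-4-enoate | C=CC(O)CC(=O)OC(C)(C)C | intermediate
27 | tert-butyl 3-oxopent-4-enoate | C=CC(=O)CC(=O)OC(C)(C)C | intermediate
28 | Michael adduct (quaternary C10; open 1,5-diketone) | C[C@@](C(=O)C(OC)OC)([C@@H]1CC[C@@H]2C[C@@]1(CO[Si](C)(C)C(C)(C)C)C[C@]2(OC(C)(C)O3)C3)CCC(=O)CC(=O)OC(C)(C)C | intermediate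
29 | aldol adduct (C5 carbinol; C4 and C5 epimers) | C[C@@]1([C@@H]2CC[C@@H]3C[C@@]2(CO[Si](C)(C)C(C)(C)C)C[C@]3(OC(C)(C)O4)C4)CCC(=O)C(C(=O)OC(C)(C)C)C1(O)C(OC)OC | intermediate
30 | ring A enone (C3 ketone, C4 ester, C4=C5) | C[C@@]1([C@@H]2CC[C@@H]3C[C@@]2(CO[Si](C)(C)C(C)(C)C)C[C@]3(OC(C)(C)O4)C4)CCC(=O)C(C(=O)OC(C)(C)C)=C1C(OC)OC | intermediate
31 | lithium enolate after reduction (C5–H set) | C[C@@]1([C@@H]2CC[C@@H]3C[C@@]2(CO[Si](C)(C)C(C)(C)C)C[C@]3(OC(C)(C)O4)C4)CCC(O[Li])=C(C(=O)OC(C)(C)C)[C@H]1C(OC)OC | intermediate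
32 | C4-methylated β-keto ester | C[C@@]1([C@@H]2CC[C@@H]3C[C@@]2(CO[Si](C)(C)C(C)(C)C)C[C@]3(OC(C)(C)O4)C4)CCC(=O)[C@@](C)(C(=O)OC(C)(C)C)[C@H]1C(OC)OC | intermediate
33 | C2=C3 enol triflate of 32 | C[C@@]1([C@@H]2CC[C@@H]3C[C@@]2(CO[Si](C)(C)C(C)(C)C)C[C@]3(OC(C)(C)O4)C4)CC=C(OS(=O)(=O)C(F)(F)F)[C@@](C)(C(=O)OC(C)(C)C)[C@H]1C(OC)OC | intermediate
34 | C3-deoxygenated ester | C[C@@]1([C@@H]2CC[C@@H]3C[C@@]2(CO[Si](C)(C)C(C)(C)C)C[C@]3(OC(C)(C)O4)C4)CCC[C@@](C)(C(=O)OC(C)(C)C)[C@H]1C(OC)OC | intermediate
35 | C7 alcohol | C[C@@]1([C@@H]2CC[C@@H]3C[C@@]2(CO)C[C@]3(OC(C)(C)O4)C4)CCC[C@@](C)(C(=O)OC(C)(C)C)[C@H]1C(OC)OC | intermediate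
36 | C7 aldehyde | C[C@@]1([C@@H]2CC[C@@H]3C[C@@]2(C=O)C[C@]3(OC(C)(C)O4)C4)CCC[C@@](C)(C(=O)OC(C)(C)C)[C@H]1C(OC)OC | intermediate
37 | CNP0159160.1 | C[C@@]1([C@@H]2CC[C@@H]3C[C@@]2(C=O)C[C@]3(O)CO)CCC[C@@](C)(C(=O)O)[C@H]1C=O | target

Total step count: 24.
Longest linear sequence: 20 steps (steps 1, 3–9, 11–15, 18–24).

Steps most likely to fail

Step 18. Ketone 23 is far less acidic than the methylene of 27, so self-condensation of 27 may outrun enolisation at C10, and the facial bias at C10 may be too small. The fallback sets out from 23 and makes the two bonds in separate, known operations. The potassium enolate (KN(SiMe3)2, THF, −78 °C) is added to 3-(trimethylsilyl)but-3-en-2-one, a vinyl ketone without an acidic methylene, to give the silyl diketone F1. NaOMe in MeOH removes silicon and closes ring A by aldol condensation to the enone F2. Reduction with Li in NH3 and trapping of the C4 enolate with CO2 gives the β-keto acid F3, which N,N′-diisopropyl-O-tert-butylisourea converts into the tert-butyl β-keto ester F4. NaH and MeI then methylate C4, and the route is rejoined at 32.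

Step 11. Bond formation at C9, which sits next to quaternary C8, may be so slow that TiCl4 attacks the acetonide or the silyl ether first. The fallback sets out from 13 and forms the C9–C10 bond intramolecularly. Reduction with NaBH4 and CeCl3·7H2O from the exo face gives the endo allylic alcohol F5. Mitsunobu esterification with propanoic acid (Ph3P, diisopropyl azodicarboxylate) inverts C12 to the exo propanoate F6. Ireland–Claisen rearrangement (LiN(i-Pr)2, Me3SiCl, THF, −78 °C → rt) transfers C10 suprafacially to the exo face of C9 and gives the unsaturated acid F7, with the double bond now at C11=C12. Me3SiCHN2 in MeOH gives the methyl ester F8, and hydrogenation over Pd/C returns to 19; steps 12 and 13 are then not needed.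

Step 19. The radical anion may expel methoxide from C6 (the vinylogous counterpart of α-alkoxy ketone cleavage), or C5 may be protonated on the wrong face. The fallback sets out from 30 and replaces electron transfer by hydride transfer from copper, with the enolate stored as a silyl enol ether. [(Ph3P)CuH]6 (5 mol %) with PhMe2SiH in toluene at rt effects 1,4-hydrosilylation, in which hydride adds to C5 anti to axial C20, and gives the dimethylphenylsilyl enol ether F9, whose C5 configuration can be checked before the next operation. MeLi in THF at 0 °C then cleaves the Si–O bond, so the route is rejoined at lithium enolate 31, which MeI (with DMPU) methylates at C4 anti to C20 to give 32.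

Further compounds
F1 | step 18 | silyl diketone from 23 and 3-(trimethylsilyl)but-3-en-2-one | C[C@@](C(=O)C(OC)OC)([C@@H]1CC[C@@H]2C[C@@]1(CO[Si](C)(C)C(C)(C)C)C[C@]2(OC(C)(C)O3)C3)CC([Si](C)(C)C)C(C)=O
F2 | step 18 | ring A enone without the C4 ester | C[C@@]1([C@@H]2CC[C@@H]3C[C@@]2(CO[Si](C)(C)C(C)(C)C)C[C@]3(OC(C)(C)O4)C4)CCC(=O)C=C1C(OC)OC
F3 | step 18 | β-keto acid (C4 carboxylic acid, C5–H set) | C[C@@]1([C@@H]2CC[C@@H]3C[C@@]2(CO[Si](C)(C)C(C)(C)C)C[C@]3(OC(C)(C)O4)C4)CCC(=O)C(C(=O)O)[C@H]1C(OC)OC
F4 | step 18 | tert-butyl β-keto ester (C4–H, C5–H) | C[C@@]1([C@@H]2CC[C@@H]3C[C@@]2(CO[Si](C)(C)C(C)(C)C)C[C@]3(OC(C)(C)O4)C4)CCC(=O)C(C(=O)OC(C)(C)C)[C@H]1C(OC)OC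
F5 | step 11 | endo allylic alcohol at C12 | C1=C[C@@H](O)[C@@H]2C[C@@]1(CO[Si](C)(C)C(C)(C)C)C[C@]2(OC(C)(C)O3)C3
F6 | step 11 | exo propanoate at C12 | C1=C[C@H](OC(=O)CC)[C@@H]2C[C@@]1(CO[Si](C)(C)C(C)(C)C)C[C@]2(OC(C)(C)O3)C3
F7 | step 11 | 2-(bicyclyl)propanoic acid with C11=C12 | OC(=O)C(C)[C@@H]1C=C[C@@H]2C[C@@]1(CO[Si](C)(C)C(C)(C)C)C[C@]2(OC(C)(C)O3)C3
F8 | step 11 | methyl ester of F7 | COC(=O)C(C)[C@@H]1C=C[C@@H]2C[C@@]1(CO[Si](C)(C)C(C)(C)C)C[C@]2(OC(C)(C)O3)C3
F9 | step 19 | dimethylphenylsilyl enol ether at C3 (C3=C4, C5–H set) | C[C@@]1([C@@H]2CC[C@@H]3C[C@@]2(CO[Si](C)(C)C(C)(C)C)C[C@]3(OC(C)(C)O4)C4)CCC(O[Si](C)(C)c5ccccc5)=C(C(=O)OC(C)(C)C)[C@H]1C(OC)OC
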